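**Retrosynthetic overview**

- The strategy rests on C2 of the 2H-chromene: a tertiary allylic aryl ether carbon bearing ring O1, a methyl group, the side-chain CH2 and the vinylic C3. It is the branched product of phenoxide attack on a geranyl-type allyl unit, and the cis C3=C4 bond from C2 to arene carbon C4a is a ring olefin that diene metathesis can close.
- Disconnections: C3=C4 (ring-closing metathesis of an ortho-vinylaryl tertiary allyl ether); O1–C2 (palladium-catalysed asymmetric allylic etherification of a 2-vinylphenol with a C20 allyl methyl carbonate); the CH2–CH2 bond next to the cyclohexene (alkylation of β-cyclogeranyl phenyl sulfone with an 8-bromogeranyl ether, then desulfonylation).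
- Ring order: the cyclohexene (β-cyclocitral) and the arene (2,5-dihydroxybenzaldehyde) are bought; the pyran ring is closed last, one step after the stereocenter is set.

Key step: step 13

Remark on the chemistry: the hand of the bisphosphine ligand is chosen to give the 2S ether from the E carbonate. The sense of induction is to be confirmed on the first run by chiral HPLC against the product of the enantiomeric ligand.

Step 1
Reactants: 1 β-cyclocitral (2,6,6-trimethylcyclohex-1-ene-1-carbaldehyde)
Product: 2 β-cyclogeraniol [(2,6,6-trimethylcyclohex-1-en-1-yl)methanol]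
Conditions: NaBH4, MeOH, 0 °C
Reagents that add atoms: none
Why: Borohydride 1,2-reduction of the hindered enal should give the allylic alcohol cleanly, since NaBH4 does not touch the tetrasubstituted olefin.

Step 2
Reactants: 2 β-cyclogeraniol
Product: 3 β-cyclogeranyl bromide [2-(bromomethyl)-1,3,3-trimethylcyclohex-1-ene]
Conditions: PBr3, pyridine (cat.), Et2O, −10 to 0 °C; used crude
Reagents that add atoms: phosphorus tribromide, BrP(Br)Br
Why: Bromination of a primary allylic alcohol with PBr3 (substitution through the phosphite ester) should proceed without allylic transposition, because the transposed bromide would be tertiary and would cost the tetrasubstituted olefin.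

Step 3
Reactants: 3 β-cyclogeranyl bromide
Product: 4 β-cyclogeranyl phenyl sulfone ({[(2,6,6-trimethylcyclohex-1-en-1-yl)methyl]sulfonyl}benzene)
Conditions: PhSO2Na, DMF, rt
Reagents that add atoms: sodium benzenesulfinate, [Na+].[O-]S(=O)c1ccccc1
Why: SN2 displacement of the primary allylic bromide by the sulfur atom of the sulfinate (sulfinate S-alkylation) should give the stable sulfone that serves as the carbanion precursor.

Step 4
Reactants: 5 geraniol [(2E)-3,7-dimethylocta-2,6-dien-1-ol]
Product: 6 geranyl TBS ether (tert-butyl{[(2E)-3,7-dimethylocta-2,6-dien-1-yl]oxy}dimethylsilane)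
Conditions: TBSCl, imidazole, DMF, 0 °C to rt
Reagents that add atoms: tert-butyldimethylsilyl chloride, CC(C)(C)[Si](C)(C)Cl
Why: Standard silylation of a primary alcohol with a silyl chloride and imidazole should protect the C1 oxygen for the oxidation, bromination and organolithium steps that follow.

Step 5
Reactants: 6 geranyl TBS ether
Product: 8 (2E,6E)-8-hydroxygeranyl TBS ether, via (2E,6E)-8-oxogeranyl TBS ether 7 (not isolated)
Conditions: SeO2 (cat.), t-BuOOH, salicylic acid (cat.), CH2Cl2, 0 °C to rt; then NaBH4, MeOH, 0 °C
Reagents that add atoms: selenium dioxide, O=[Se]=O; tert-butyl hydroperoxide, CC(C)(C)OO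
Why: Catalytic SeO2 allylic oxidation (ene reaction followed by 2,3-sigmatropic shift) should attack the E methyl group of the more electron-rich terminal olefin, and the NaBH4 treatment should return the over-oxidised portion, enal 7, to the same E allylic alcohol.

Step 6
Reactants: 8 (2E,6E)-8-hydroxygeranyl TBS ether
Product: 9 (2E,6E)-8-bromogeranyl TBS ether
Conditions: CBr4, PPh3, CH2Cl2, −20 to 0 °C; used promptly
Reagents that add atoms: carbon tetrabromide, BrC(Br)(Br)Br
Why: Appel bromination under neutral conditions should replace the primary allylic hydroxyl by bromide through SN2 attack on the alkoxyphosphonium ion, keeping the E geometry and the silyl ether.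

Step 7
Reactants: 4 β-cyclogeranyl phenyl sulfone; 9 (2E,6E)-8-bromogeranyl TBS ether
Product: 11 C20 sulfone TBS ether (racemic at the sulfonyl-bearing carbon), via α-lithio sulfone 10 (not isolated)
Conditions: n-BuLi, THF, −78 °C; then 9, −78 to −20 °C
Reagents that add atoms: none
Why: Alkylation of an α-sulfonyl carbanion: deprotonation of 4 gives the sulfone-stabilised anion 10, which should react at its α carbon (the γ carbon is a fully substituted ring carbon) with the unhindered primary allylic bromide by SN2 to join the two halves, the new sulfonyl-bearing center being racemic and removed in step 8.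

Step 8
Reactants: 11 C20 sulfone TBS ether
Product: 12 C20 TBS ether (tert-butyl{[(2E,6E)-3,7-dimethyl-9-(2,6,6-trimethylcyclohex-1-en-1-yl)nona-2,6-dien-1-yl]oxy}dimethylsilane)
Conditions: PdCl2(dppp) (5 mol%), LiBHEt3, THF, 0 °C
Reagents that add atoms: none
Why: Palladium-catalysed reductive desulfonylation of an allylic sulfone: zerovalent palladium generated in situ should ionise the allylic C–S bond and pass hydride to the less hindered chain-side terminus of the allyl unit, which keeps the ring olefin tetrasubstituted and leaves the two E olefins and the silyl ether alone.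

Step 9
Reactants: 12 C20 TBS ether
Product: 13 C20 alcohol [(2E,6E)-3,7-dimethyl-9-(2,6,6-trimethylcyclohex-1-en-1-yl)nona-2,6-dien-1-ol]
Conditions: TBAF, THF, 0 °C to rt
Reagents that add atoms: none
Why: Fluoride-induced cleavage of the Si–O bond (desilylation) should free the primary allylic alcohol without affecting any olefin.

Step 10
Reactants: 13 C20 alcohol
Product: 14 C20 methyl carbonate [methyl (2E,6E)-3,7-dimethyl-9-(2,6,6-trimethylcyclohex-1-en-1-yl)nona-2,6-dien-1-yl carbonate]
Conditions: ClCO2Me, pyridine, CH2Cl2, 0 °C
Reagents that add atoms: methyl chloroformate, COC(=O)Cl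
Why: Acylation of the primary allylic alcohol with a chloroformate and pyridine should give the methyl carbonate, a leaving group that ionises readily to an allylpalladium complex and supplies its own base.

Step 11
Reactants: 15 2,5-dihydroxybenzaldehyde
Product: 16 2-hydroxy-5-(triisopropylsilyloxy)benzaldehyde
Conditions: TIPSCl (1.05 equiv), imidazole, DMF, 0 °C
Reagents that add atoms: triisopropylsilyl chloride, CC(C)[Si](Cl)(C(C)C)C(C)C
Why: Selective silylation should occur at the 5-hydroxyl because the 2-hydroxyl is held in a hydrogen bond to the aldehyde and is both less nucleophilic and more hindered.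

Step 12
Reactants: 16 2-hydroxy-5-(triisopropylsilyloxy)benzaldehyde
Product: 17 4-(triisopropylsilyloxy)-2-vinylphenol
Conditions: Ph3PCH3Br (2.6 equiv), NaN(SiMe3)2 (2.5 equiv), THF, 0 °C; then 16, 0 °C to rt; NH4Cl work-up; used fresh
Reagents that add atoms: methyltriphenylphosphonium bromide, C[P+](c1ccccc1)(c1ccccc1)c1ccccc1.[Br-]
Why: Wittig methylenation with excess ylide should convert the aldehyde into the vinyl group, one equivalent of ylide being spent on the phenol, whose phenoxide does not interfere with olefination.

Step 13
Reactants: 14 C20 methyl carbonate; 17 4-(triisopropylsilyloxy)-2-vinylphenol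
Product: 18 (S)-tertiary allyl aryl ether diene (triisopropyl{4-[((3S,6E)-3,7-dimethyl-9-(2,6,6-trimethylcyclohex-1-en-1-yl)nona-1,6-dien-3-yl)oxy]-3-vinylphenoxy}silane)
Conditions: Pd2(dba)3·CHCl3 (1.5 mol%), DACH-phenyl Trost ligand {N,N'-(trans-cyclohexane-1,2-diyl)bis[2-(diphenylphosphanyl)benzamide], 4.5 mol%, used as whichever enantiomer delivers the (S) ether}, Bu4NCl (30 mol%), CH2Cl2 (0.05 M), rt, argon
Reagents that add atoms: none
Why: Zerovalent palladium ionises the primary allylic carbonate of 14 with loss of CO2, the methoxide set free deprotonates 17, and the phenoxide adds to the trisubstituted terminus of the allylpalladium cation on the face away from the metal; the closest known reaction type is the Tsuji–Trost asymmetric allylic etherification of para-alkoxyphenols with geranyl methyl carbonate. No ring is closed in this step: only the O1–C2 bond is made, which joins the arene to the C20 chain, and the pyran ring follows in step 14. The single stereocenter C2 is set as S by the chiral pocket of the twofold-symmetric bisphosphine acting on an allyl unit whose substituent geometry is fixed by the 2E olefin carried over from geraniol, and the dilute, chloride-containing medium is chosen so that the diastereomeric allyl complexes interconvert faster than they are attacked, leaving the choice of face to the ligand. The step needs branched-over-linear regioselectivity and one enantioface: the regioselectivity should hold because 14 is locally identical to geranyl methyl carbonate, the electron-rich phenoxide of 17 attacks the more substituted, more electrophilic terminus, and once bound it is too poor a leaving group for the tertiary ether to be re-ionised and drained into the linear isomer. The styrene, the remote tri- and tetrasubstituted olefins and the aryl silyl ether are spectators under these neutral room-temperature conditions.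

Step 14
Reactants: 18 (S)-tertiary allyl aryl ether diene
Product: 19 (S)-chromene TIPS ether (triisopropyl({(2S)-2-methyl-2-[(3E)-4-methyl-6-(2,6,6-trimethylcyclohex-1-en-1-yl)hex-3-en-1-yl]-2H-chromen-6-yl}oxy)silane)
Conditions: first-generation Grubbs catalyst RuCl2(PCy3)2(=CHPh) (5 mol%), CH2Cl2 (0.01 M), rt to 40 °C, argon
Reagents that add atoms: none
Why: Ring-closing metathesis of two monosubstituted olefins held 1,6 through the aryl ether: the ruthenium alkylidene should form at the unhindered styrene and close onto the neighbouring tertiary vinyl group to give the six-membered pyran ring with its cis C3=C4 bond and ethylene, while a catalyst that is sluggish with tri- and tetrasubstituted olefins leaves the chain and ring olefins alone and the mild temperature avoids aromatic Claisen rearrangement at C2.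

Step 15
Reactants: 19 (S)-chromene TIPS ether
Product: 20 target, (2S)-2-methyl-2-[(3E)-4-methyl-6-(2,6,6-trimethylcyclohex-1-en-1-yl)hex-3-en-1-yl]-2H-chromen-6-ol
Conditions: TBAF, AcOH (1:1), degassed THF, 0 °C, argon
Reagents that add atoms: none
Why: Fluoride cleavage of the aryl silyl ether (desilylation), buffered with AcOH and run under argon, should free the air-sensitive chromenol without touching C2 or the olefins.

**Compound list**

1 | β-cyclocitral | CC1=C(C=O)C(C)(C)CCC1 | starting material
2 | β-cyclogeraniol | CC1=C(CO)C(C)(C)CCC1 | intermediate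
3 | β-cyclogeranyl bromide | CC1=C(CBr)C(C)(C)CCC1 | intermediate
4 | β-cyclogeranyl phenyl sulfone | CC1=C(CS(=O)(=O)c2ccccc2)C(C)(C)CCC1 | intermediate
5 | geraniol | CC(C)=CCC/C(C)=C/CO | starting material
6 | geranyl TBS ether | CC(C)=CCC/C(C)=C/CO[Si](C)(C)C(C)(C)C | intermediate
7 | (2E,6E)-8-oxogeranyl TBS ether (not isolated) | O=C/C(C)=C/CC/C(C)=C/CO[Si](C)(C)C(C)(C)C | intermediate
8 | (2E,6E)-8-hydroxygeranyl TBS ether | OC/C(C)=C/CC/C(C)=C/CO[Si](C)(C)C(C)(C)C | intermediate
9 | (2E,6E)-8-bromogeranyl TBS ether | BrC/C(C)=C/CC/C(C)=C/CO[Si](C)(C)C(C)(C)C | intermediate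
10 | α-lithio β-cyclogeranyl phenyl sulfone (not isolated) | [Li]C(C1=C(C)CCCC1(C)C)S(=O)(=O)c1ccccc1 | intermediate
11 | C20 sulfone TBS ether, racemic at the sulfonyl-bearing carbon | CC1=C(C(C/C(C)=C/CC/C(C)=C/CO[Si](C)(C)C(C)(C)C)S(=O)(=O)c2ccccc2)C(C)(C)CCC1 | intermediate
12 | C20 TBS ether, (2E,6E)-7,8,11,12-tetrahydroretinyl TBS ether | CC1=C(CC/C(C)=C/CC/C(C)=C/CO[Si](C)(C)C(C)(C)C)C(C)(C)CCC1 | intermediate
13 | C20 alcohol, (2E,6E)-7,8,11,12-tetrahydroretinol | CC1=C(CC/C(C)=C/CC/C(C)=C/CO)C(C)(C)CCC1 | intermediate
14 | C20 methyl carbonate | CC1=C(CC/C(C)=C/CC/C(C)=C/COC(=O)OC)C(C)(C)CCC1 | intermediate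
15 | 2,5-dihydroxybenzaldehyde | O=Cc1cc(O)ccc1O | starting material
16 | 2-hydroxy-5-(triisopropylsilyloxy)benzaldehyde | O=Cc1cc(O[Si](C(C)C)(C(C)C)C(C)C)ccc1O | intermediate
17 | 4-(triisopropylsilyloxy)-2-vinylphenol | C=Cc1cc(O[Si](C(C)C)(C(C)C)C(C)C)ccc1O | intermediate
18 | (S)-tertiary allyl aryl ether diene | CC1=C(CC/C(C)=C/CC[C@@](C)(C=C)Oc2ccc(O[Si](C(C)C)(C(C)C)C(C)C)cc2C=C)C(C)(C)CCC1 | intermediate
19 | (S)-chromene TIPS ether | CC1=C(CC/C(C)=C/CC[C@@]2(C)C=Cc3cc(O[Si](C(C)C)(C(C)C)C(C)C)ccc3O2)C(C)(C)CCC1 | intermediate
20 | target, (2S)-2-methyl-2-[(3E)-4-methyl-6-(2,6,6-trimethylcyclohex-1-en-1-yl)hex-3-en-1-yl]-2H-chromen-6-ol | CC1=C(CC/C(C)=C/CC[C@@]2(C)C=Cc3cc(O)ccc3O2)C(C)(C)CCC1 | target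

**Step count**

Total: 15 steps. Longest linear sequence: 10 steps (from geraniol 5 through steps 4–10 and 13–15, or equally from β-cyclocitral 1 through steps 1–3, 7–10 and 13–15).

**Steps most likely to fail, with fallbacks**

Step 13 (asymmetric allylic etherification).
- What may go wrong: the phenoxide may attack the primary allyl terminus, or the tertiary ether may be re-ionised by palladium and drift to the linear isomer. Attack may also outpace interconversion of the diastereomeric allyl complexes, so that the face is not selected. The electron-rich vinylphenol may oligomerise before it is etherified.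
- Fallback: this sets out from alcohol 13 and replaces catalyst control of C2 by separation. MnO2 (CH2Cl2, rt) should oxidise 13 to (2E,6E)-3,7-dimethyl-9-(2,6,6-trimethylcyclohex-1-en-1-yl)nona-2,6-dienal F1. F1 and commercial 4-(tert-butyldimethylsilyloxy)phenol, heated with PhB(OH)2 and AcOH in toluene with azeotropic removal of water, should undergo boronate-templated ortho condensation and oxa-6π ring closure to the racemic chromene TBS ether F2. Preparative HPLC on a chiral stationary phase should give the (2S)-chromene TBS ether F3. AcOH-buffered TBAF (THF, 0 °C, argon) should then give 20, where the fallback rejoins the route; 18 and 19 are bypassed.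

Step 8 (reductive desulfonylation).
- What may go wrong: hydride may be passed to the ring terminus of the allyl unit, or base may isomerise the product, moving the ring olefin into the exocyclic position. Ionisation of the hindered C–S bond may also be slow, leaving sulfone unreduced.
- Fallback: this sets out from alcohol 2 and bromide 9 and joins the halves without an activating group. PPh3 and N-chlorosuccinimide (CH2Cl2, 0 °C) should convert 2 into β-cyclogeranyl chloride F4. F4 and activated barium (from BaI2 and Li/biphenyl, THF, −78 °C) should give β-cyclogeranylbarium chloride F5. F5 should couple with bromide 9 at −78 °C at its metal-bearing carbon by direct displacement (α,α′-selective allylbarium–allyl halide coupling, which keeps olefin position and geometry). This gives 12, where the fallback rejoins the route; steps 3, 7 and 8 are replaced.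

Step 5 (allylic oxidation).
- What may go wrong: over-oxidation to enal and acid, oxidation at the internal allylic CH2 groups, and erosion of the silyl ether by the acidic selenium species may leave little of 8.
- Fallback: this sets out from 6 and builds the E hydroxymethyl terminus by cleavage and olefination instead of C–H oxidation. mCPBA (1 equiv, NaHCO3, CH2Cl2, −20 °C) should epoxidise the more electron-rich terminal olefin to 6,7-epoxygeranyl TBS ether F6. H5IO6 (THF–Et2O, 0 °C, short contact) should cleave F6 to (4E)-6-(tert-butyldimethylsilyloxy)-4-methylhex-4-enal F7. The stabilised ylide Ph3P=C(CH3)CO2Et (CH2Cl2, rt) should give ethyl (2E,6E)-8-(tert-butyldimethylsilyloxy)-2,6-dimethylocta-2,6-dienoate F8 by E-selective Wittig olefination. i-Bu2AlH (CH2Cl2, −78 °C) should reduce F8 to 8, where the fallback rejoins the route.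

**Further compounds**

F1 | step 13 | (2E,6E)-3,7-dimethyl-9-(2,6,6-trimethylcyclohex-1-en-1-yl)nona-2,6-dienal | CC1=C(CC/C(C)=C/CC/C(C)=C/C=O)C(C)(C)CCC1
F2 | step 13 | racemic chromene TBS ether | CC1=C(CC/C(C)=C/CCC2(C)C=Cc3cc(O[Si](C)(C)C(C)(C)C)ccc3O2)C(C)(C)CCC1
F3 | step 13 | (2S)-chromene TBS ether | CC1=C(CC/C(C)=C/CC[C@@]2(C)C=Cc3cc(O[Si](C)(C)C(C)(C)C)ccc3O2)C(C)(C)CCC1
F4 | step 8 | β-cyclogeranyl chloride | CC1=C(CCl)C(C)(C)CCC1
F5 | step 8 | β-cyclogeranylbarium chloride | CC1=C(C[Ba]Cl)C(C)(C)CCC1
F6 | step 5 | 6,7-epoxygeranyl TBS ether | CC1(C)OC1CC/C(C)=C/CO[Si](C)(C)C(C)(C)C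
F7 | step 5 | (4E)-6-(tert-butyldimethylsilyloxy)-4-methylhex-4-enal | O=CCC/C(C)=C/CO[Si](C)(C)C(C)(C)C
F8 | step 5 | ethyl (2E,6E)-8-(tert-butyldimethylsilyloxy)-2,6-dimethylocta-2,6-dienoate | CCOC(=O)/C(C)=C/CC/C(C)=C/CO[Si](C)(C)C(C)(C)C
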